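The oxane ring is cut at C2–C3. C2 is the benzylic carbon that links ring oxygen O1 to the 3,4,5-trioxygenated aryl ring; before ring closure it is only the CH2 of an alkoxy-rich benzyl ether on the oxygen of C6, and its C–H bond is the handle. In a single operation DDQ converts that CH2 into an oxocarbenium ion, which a tethered enol acetate captures, so the C2–C3 bond, the tetrahydropyran-4-one ring and the C2 stereocentre (cis to C6) form together. The precursor is an acyclic 2-acetoxyallyl carbinol ether with one stereocentre, a 3,4-bis(benzyloxy)-5-methoxybenzyl group on oxygen and a deactivating pivalate on the remote phenol.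

Key step: step 9

Remark: the target is read as the all-cis (2S,4R,6S)-oxane (aryl at C2, hydroxyl at C4 and arylethyl at C6 all equatorial); 3-(4-hydroxyphenyl)propan-1-ol, allenylboronic acid pinacol ester and (R)-TRIP are taken as commercial.

Step 1
Reactants: 1 3,4-dihydroxy-5-methoxybenzaldehyde (5-hydroxyvanillin)
Product: 2 3,4-bis(benzyloxy)-5-methoxybenzaldehyde
Conditions: BnBr (2.5 equiv), K2CO3 (3 equiv), DMF, 60 °C
Reagents that add atoms: benzyl bromide, BrCc1ccccc1
Why: Williamson ether synthesis, in which both phenoxides (the 4-OH is activated by the para aldehyde, the 3-OH follows with excess base) displace bromide from benzyl bromide by SN2.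

Step 2
Reactants: 2 3,4-bis(benzyloxy)-5-methoxybenzaldehyde
Product: 3 [3,4-bis(benzyloxy)-5-methoxyphenyl]methanol
Conditions: NaBH4, MeOH/THF, 0 °C
Reagents that add atoms: none
Why: Borohydride reduction of an aryl aldehyde to the benzyl alcohol, with the aryl benzyl and methyl ethers inert.

Step 3
Reactants: 3 [3,4-bis(benzyloxy)-5-methoxyphenyl]methanol
Product: 4 3,4-bis(benzyloxy)-5-methoxybenzyl 2,2,2-trichloroacetimidate
Conditions: Cl3CCN (1.5 equiv), DBU (0.1 equiv), CH2Cl2, 0 °C
Reagents that add atoms: trichloroacetonitrile, N#CC(Cl)(Cl)Cl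
Why: Base-catalysed addition of the benzylic alkoxide to the nitrile (trichloroacetimidate formation), the standard way to make an alkoxybenzyl donor for acid-catalysed etherification.

Step 4
Reactants: 5 3-(4-hydroxyphenyl)propan-1-ol
Product: 6 4-(3-hydroxypropyl)phenyl pivalate
Conditions: PivCl (1.05 equiv), 1 M aq. NaOH (1.1 equiv), Bu4NHSO4 (cat.), CH2Cl2, 0 °C
Reagents that add atoms: pivaloyl chloride, CC(C)(C)C(Cl)=O
Why: Schotten–Baumann acylation under phase transfer, in which only the phenol is ionised by aqueous hydroxide and the phenoxide is acylated while the neutral primary alcohol is left alone.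

Step 5
Reactants: 6 4-(3-hydroxypropyl)phenyl pivalate
Product: 7 4-(3-oxopropyl)phenyl pivalate
Conditions: Dess–Martin periodinane (1.2 equiv), CH2Cl2, 0 °C to rt
Reagents that add atoms: none
Why: Dess–Martin oxidation of a primary alcohol stops at the aldehyde, and its neutral conditions keep the aryl pivalate.

Step 6
Reactants: 7 4-(3-oxopropyl)phenyl pivalate; 8 allenylboronic acid pinacol ester
Product: 10 (S)-4-(3-hydroxyhex-5-yn-1-yl)phenyl pivalate, via pinacol borate ester 9 (not isolated)
Conditions: 8 (1.5 equiv), (R)-TRIP (10 mol%), 4 Å MS, toluene, −20 °C; aqueous work-up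
Reagents that add atoms: none
Why: Chiral phosphoric acid-catalysed propargylation with an allenylboronate, which adds through a closed six-membered chair transition state (SE2′, so only the homopropargylic alcohol forms) in which (R)-TRIP binds a boronate oxygen and the formyl hydrogen and should direct attack to the Re face of the aldehyde, the (S) configuration here because the propargyl group outranks the arylethyl chain.

Step 7
Reactants: 10 (S)-4-(3-hydroxyhex-5-yn-1-yl)phenyl pivalate; 4 3,4-bis(benzyloxy)-5-methoxybenzyl 2,2,2-trichloroacetimidate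
Product: 11 (S)-4-{3-[(3,4-bis(benzyloxy)-5-methoxybenzyl)oxy]hex-5-yn-1-yl}phenyl pivalate
Conditions: 4 (1.5 equiv), TMSOTf (5 mol%), 4 Å MS, CH2Cl2, −20 to 0 °C
Reagents that add atoms: none
Why: Acid-catalysed trichloroacetimidate benzylation (transfer of the alkoxy-stabilised benzyl cation to the alcohol oxygen), chosen because a basic Williamson etherification would cleave the aryl pivalate, and leaving the carbinol stereocentre untouched since its C–O bond is not broken.

Step 8
Reactants: 11 (S)-4-{3-[(3,4-bis(benzyloxy)-5-methoxybenzyl)oxy]hex-5-yn-1-yl}phenyl pivalate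
Product: 12 (S)-4-{[3,4-bis(benzyloxy)-5-methoxybenzyl]oxy}-6-[4-(pivaloyloxy)phenyl]hex-1-en-2-yl acetate
Conditions: AcOH (2 equiv), [Ru(p-cymene)Cl2]2 (2 mol%), tri(2-furyl)phosphine (4 mol%), Na2CO3 (10 mol%), toluene, 80 °C
Reagents that add atoms: acetic acid, CC(=O)O
Why: Ruthenium-catalysed Markovnikov hydro-acyloxylation of a terminal alkyne, which places the acetate on the internal carbon and gives the 2-acetoxy-1-alkene without touching the ether or the esters.

Step 9
Reactants: 12 (S)-4-{[3,4-bis(benzyloxy)-5-methoxybenzyl]oxy}-6-[4-(pivaloyloxy)phenyl]hex-1-en-2-yl acetate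
Product: 15 (2S,6S)-2-[3,4-bis(benzyloxy)-5-methoxyphenyl]-6-{2-[4-(pivaloyloxy)phenyl]ethyl}tetrahydro-4H-pyran-4-one, via (E)-aryl oxocarbenium ion 13 (not isolated), via O-acetyl oxocarbenium ion 14 (not isolated)
Conditions: DDQ (2 equiv), 2,6-dichloropyridine (4 equiv), LiClO4 (cat.), 4 Å MS, 1,2-dichloroethane, rt; aq. NaHCO3 work-up
Reagents that add atoms: none
Why: DDQ takes an electron from the trialkoxy arene of 12 and then the benzylic hydrogen, giving the (E)-aryl oxocarbenium ion 13; the terminal carbon of the enol acetate (future C3) adds to its carbon (C2), and the O-acetyl oxocarbenium ion 14 so formed hands its acetyl group to the reduced quinone or the pyridine base, leaving ketone 15. The closest known reaction type is the DDQ-mediated oxidative benzylic C–H cleavage of electron-rich benzyl ethers with enol acetate trapping, an oxidatively triggered Prins-type cyclisation to 2,6-cis-tetrahydropyran-4-ones. The oxane ring closes in the 6-endo-trig mode, the C2=O1 and C3=C4 π bonds both lying inside the new ring. C2 is controlled by the chair transition state: the E geometry of the oxocarbenium ion puts the aryl group equatorial and the existing (S) centre at C6 puts its arylethyl chain equatorial, so the 2,6-cis (2S,6S) ketone should form. The step needs site selectivity for the ArCH2–O methylene, which the substrate secures because only the trialkoxy ring is electron-rich enough for DDQ (the pivalate deactivates the other arene) and the OCH2Ph hydrogens are not conjugated with the oxidised ring. 2,6-Dichloropyridine buffers the acidic hydroquinone so that the enol acetate and the benzyl ethers persist, and the ring ketone inductively disfavours a second hydride loss at C2.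

Step 10
Reactants: 15 (2S,6S)-2-[3,4-bis(benzyloxy)-5-methoxyphenyl]-6-{2-[4-(pivaloyloxy)phenyl]ethyl}tetrahydro-4H-pyran-4-one
Product: 17 (2S,4R,6S)-2-[3,4-bis(benzyloxy)-5-methoxyphenyl]-6-[2-(4-hydroxyphenyl)ethyl]tetrahydro-2H-pyran-4-ol, via hydroxy pivalate 16 (not isolated)
Conditions: LiAlH4 (3 equiv), THF, −78 °C to 0 °C; aq. Rochelle salt work-up
Reagents that add atoms: none
Why: Hydride reduction of a conformationally locked tetrahydropyran-4-one, in which the small aluminium hydride attacks the chair (both ring substituents equatorial) along the axial trajectory and should set C4 as the equatorial, all-cis (4R) alcohol, while on warming the same reagent reduces the aryl pivalate to the free phenol and leaves the benzyl ethers alone.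

Step 11
Reactants: 17 (2S,4R,6S)-2-[3,4-bis(benzyloxy)-5-methoxyphenyl]-6-[2-(4-hydroxyphenyl)ethyl]tetrahydro-2H-pyran-4-ol
Product: 18 (2S,4R,6S)-2-(3,4-dihydroxy-5-methoxyphenyl)-6-[2-(4-hydroxyphenyl)ethyl]tetrahydro-2H-pyran-4-ol (CNP0186008.1)
Conditions: H2 (1 atm), 10% Pd/C, EtOAc/MeOH, rt; work-up under argon
Reagents that add atoms: none
Why: Heterogeneous hydrogenolysis of the two aryl benzyl ethers, which should be much faster than cleavage of the dialkyl benzylic C2–O1 bond in a neutral solvent, releases the air-sensitive catechol under non-oxidising conditions with all three stereocentres untouched.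

Compound list
1 | 3,4-dihydroxy-5-methoxybenzaldehyde (5-hydroxyvanillin) | COc1cc(C=O)cc(O)c1O | starting material
2 | 3,4-bis(benzyloxy)-5-methoxybenzaldehyde | COc1cc(C=O)cc(OCc2ccccc2)c1OCc3ccccc3 | intermediate
3 | [3,4-bis(benzyloxy)-5-methoxyphenyl]methanol | COc1cc(CO)cc(OCc2ccccc2)c1OCc3ccccc3 | intermediate
4 | 3,4-bis(benzyloxy)-5-methoxybenzyl 2,2,2-trichloroacetimidate | COc1cc(COC(=N)C(Cl)(Cl)Cl)cc(OCc2ccccc2)c1OCc3ccccc3 | intermediate
5 | 3-(4-hydroxyphenyl)propan-1-ol | OCCCc1ccc(O)cc1 | starting material
6 | 4-(3-hydroxypropyl)phenyl pivalate | CC(C)(C)C(=O)Oc1ccc(CCCO)cc1 | intermediate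
7 | 4-(3-oxopropyl)phenyl pivalate | CC(C)(C)C(=O)Oc1ccc(CCC=O)cc1 | intermediate
8 | allenylboronic acid pinacol ester, 4,4,5,5-tetramethyl-2-(propa-1,2-dien-1-yl)-1,3,2-dioxaborolane | C=C=CB1OC(C)(C)C(C)(C)O1 | starting material
9 | 4-{(3S)-3-[(4,4,5,5-tetramethyl-1,3,2-dioxaborolan-2-yl)oxy]hex-5-yn-1-yl}phenyl pivalate (pinacol borate ester of 10, formed in the flask) | CC1(C)OB(O[C@@H](CCc2ccc(OC(=O)C(C)(C)C)cc2)CC#C)OC1(C)C | intermediate
10 | (S)-4-(3-hydroxyhex-5-yn-1-yl)phenyl pivalate | O[C@@H](CCc1ccc(OC(=O)C(C)(C)C)cc1)CC#C | intermediate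
11 | (S)-4-{3-[(3,4-bis(benzyloxy)-5-methoxybenzyl)oxy]hex-5-yn-1-yl}phenyl pivalate | COc1cc(CO[C@@H](CCc2ccc(OC(=O)C(C)(C)C)cc2)CC#C)cc(OCc3ccccc3)c1OCc4ccccc4 | intermediate
12 | (S)-4-{[3,4-bis(benzyloxy)-5-methoxybenzyl]oxy}-6-[4-(pivaloyloxy)phenyl]hex-1-en-2-yl acetate (key-step precursor) | COc1cc(CO[C@@H](CCc2ccc(OC(=O)C(C)(C)C)cc2)CC(=C)OC(C)=O)cc(OCc3ccccc3)c1OCc4ccccc4 | intermediate
13 | (E)-[3,4-bis(benzyloxy)-5-methoxybenzylidene]{(3S)-5-acetoxy-1-[4-(pivaloyloxy)phenyl]hex-5-en-3-yl}oxonium (oxocarbenium ion, formed in the flask) | COc1cc(/C=[O+]/[C@@H](CCc2ccc(OC(=O)C(C)(C)C)cc2)CC(=C)OC(C)=O)cc(OCc3ccccc3)c1OCc4ccccc4 | intermediate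
14 | (2S,6S)-ketone 15 carrying an acetyl group on the C4 carbonyl oxygen (O-acetyl oxocarbenium ion, formed in the flask) | COc1cc([C@@H]2CC(=[O+]C(C)=O)C[C@H](CCc3ccc(OC(=O)C(C)(C)C)cc3)O2)cc(OCc4ccccc4)c1OCc5ccccc5 | intermediate
15 | (2S,6S)-2-[3,4-bis(benzyloxy)-5-methoxyphenyl]-6-{2-[4-(pivaloyloxy)phenyl]ethyl}tetrahydro-4H-pyran-4-one (key-step product) | COc1cc([C@@H]2CC(=O)C[C@H](CCc3ccc(OC(=O)C(C)(C)C)cc3)O2)cc(OCc4ccccc4)c1OCc5ccccc5 | intermediate
16 | 4-{2-[(2S,4R,6S)-6-[3,4-bis(benzyloxy)-5-methoxyphenyl]-4-hydroxytetrahydro-2H-pyran-2-yl]ethyl}phenyl pivalate (formed in the flask as its aluminium alkoxide) | COc1cc([C@@H]2C[C@H](O)C[C@H](CCc3ccc(OC(=O)C(C)(C)C)cc3)O2)cc(OCc4ccccc4)c1OCc5ccccc5 | intermediate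
17 | (2S,4R,6S)-2-[3,4-bis(benzyloxy)-5-methoxyphenyl]-6-[2-(4-hydroxyphenyl)ethyl]tetrahydro-2H-pyran-4-ol | COc1cc([C@@H]2C[C@H](O)C[C@H](CCc3ccc(O)cc3)O2)cc(OCc4ccccc4)c1OCc5ccccc5 | intermediate
18 | (2S,4R,6S)-2-(3,4-dihydroxy-5-methoxyphenyl)-6-[2-(4-hydroxyphenyl)ethyl]tetrahydro-2H-pyran-4-ol | COc1cc([C@@H]2C[C@H](O)C[C@H](CCc3ccc(O)cc3)O2)cc(O)c1O | target

Total step count: 11.
Longest linear sequence: 8 steps (5 to 18 through steps 4–11; the branch from 1, steps 1–3 and 7–11, is equally long).

Steps most likely to fail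

1. Step 9 (oxidative cyclisation). Three processes could defeat it:
- hydride abstraction may be slow, because the central alkoxy group of the 3,4,5-pattern is twisted out of conjugation;
- traces of water may intercept ion 13, which amounts to oxidative loss of the benzyl group;
- the product may be oxidised a second time at C2.

The fallback is a Prins cyclisation that sets out from aldehydes 7 and 2 and rejoins the route at 17. Aldehyde 7 would be allylated with allylboronic acid pinacol ester and (R)-TRIP in toluene at −30 °C (same Re-face model as step 6) to give (S)-4-(3-hydroxyhex-5-en-1-yl)phenyl pivalate F1. F1 and aldehyde 2 in trifluoroacetic acid/CH2Cl2 (0 °C to rt) would condense to an (E)-oxocarbenium ion of the same kind, which closes through the all-equatorial chair and takes up trifluoroacetate equatorially at C4. This would give (2S,4R,6S)-2-[3,4-bis(benzyloxy)-5-methoxyphenyl]-6-{2-[4-(pivaloyloxy)phenyl]ethyl}tetrahydro-2H-pyran-4-yl trifluoroacetate F2. K2CO3 in methanol would then cleave both the trifluoroacetate and the pivalate and deliver 17, so that steps 6–10 are bypassed.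

2. Step 6 (asymmetric propargylation). Enantioselectivity may be insufficient with an unbranched aliphatic aldehyde, or induction may run in the sense opposite to the one expected. Both would be checked on 10 by Mosher ester analysis and chiral HPLC.

The fallback sets the stereocentre by kinetic resolution of an epoxide and runs from aldehyde 7 back to 10. Corey–Chaykovsky methylenation of 7 (trimethylsulfonium iodide, n-BuLi, THF, −10 °C to rt) would give racemic 4-[2-(oxiran-2-yl)ethyl]phenyl pivalate F3. Hydrolytic kinetic resolution with (S,S)-(salen)Co(III)OAc and 0.55 equiv of water would hydrolyse the (R)-epoxide and leave (S)-4-[2-(oxiran-2-yl)ethyl]phenyl pivalate F4. Opening of F4 at its terminal carbon with lithium (trimethylsilyl)acetylide and BF3·OEt2 in THF at −78 °C would give (S)-4-[3-hydroxy-6-(trimethylsilyl)hex-5-yn-1-yl]phenyl pivalate F5, with the configuration retained because the stereocentre is not attacked. Silver-catalysed protiodesilylation (AgNO3 cat., aqueous acetone), which spares the aryl pivalate, would return 10.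

3. Step 11 (hydrogenolysis). Over-reduction may open the ring at the benzylic C2–O1 bond, and the liberated catechol may oxidise in air during isolation.

The fallback replaces catalytic reduction by Lewis-acid debenzylation and runs from 17 directly to 18. BCl3 with pentamethylbenzene as a non-basic benzyl-cation scavenger in CH2Cl2 at −78 °C would be used, followed by a methanol quench under argon. This is known to cleave aryl benzyl ethers while sparing aryl methyl ethers and secondary alcohols at that temperature, and no hydrogenation catalyst comes near the C2–O1 bond.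

Further compounds
F1 | step 9 | (S)-4-(3-hydroxyhex-5-en-1-yl)phenyl pivalate | O[C@@H](CCc1ccc(OC(=O)C(C)(C)C)cc1)CC=C
F2 | step 9 | (2S,4R,6S)-2-[3,4-bis(benzyloxy)-5-methoxyphenyl]-6-{2-[4-(pivaloyloxy)phenyl]ethyl}tetrahydro-2H-pyran-4-yl trifluoroacetate | COc1cc([C@@H]2C[C@H](OC(=O)C(F)(F)F)C[C@H](CCc3ccc(OC(=O)C(C)(C)C)cc3)O2)cc(OCc4ccccc4)c1OCc5ccccc5
F3 | step 6 | racemic 4-[2-(oxiran-2-yl)ethyl]phenyl pivalate | CC(C)(C)C(=O)Oc1ccc(CCC2CO2)cc1
F4 | step 6 | (S)-4-[2-(oxiran-2-yl)ethyl]phenyl pivalate | CC(C)(C)C(=O)Oc1ccc(CC[C@H]2CO2)cc1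
F5 | step 6 | (S)-4-[3-hydroxy-6-(trimethylsilyl)hex-5-yn-1-yl]phenyl pivalate | C[Si](C)(C)C#CC[C@@H](O)CCc1ccc(OC(=O)C(C)(C)C)cc1
F0 | step 11 | none | none
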